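The easiest flask to start from is Wednesday's, which runs at 100 °C, where the constants stand as given. You wanted a quick number, and your hunch was that cold flasks lack time while hot ones lose material to side routes, so here is the job and then what I would sign.

common to all: starting material 1.5 M; coupling partner 1.42 M; protic impurity 0.450 M; time 3.0 min
- Monday's: temperature 10 °C
- Saturday's: temperature 40 °C
- Thursday's: temperature 70 °C
- Wednesday's: temperature 100 °C

- the flask that comes out highest in amount of target, in percent of the starting material charged, or "all alike" when all lie within 1.5 percentage points (Monday's / Saturday's / Thursday's / Wednesday's / all alike)
- target at the end, in percent of the starting material charged, Monday's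
- target at the end, in percent of the starting material charged, Saturday's
- target at the end, in percent of the starting material charged, Thursday's
- target at the end, in percent of the starting material charged, Wednesday's

- percent here means starting material units held: one side product B or homo dimer counts as two
- a step written with two of one species runs at k times the square of its concentration and takes two of it each time
- constants are those at 100 °C; use the activation energies for any other temperature

    starting material + coupling partner → target (k1 = 0.053 M⁻¹ s⁻¹, Ea1 = 74.0 kJ mol⁻¹)
    starting material → side product A (k2 = 0.052 s⁻¹, Ea2 = 105 kJ mol⁻¹)
    2 starting material → side product B (k3 = 0.020 M⁻¹ s⁻¹, Ea3 = 66.0 kJ mol⁻¹)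
    2 starting material → homo dimer (k4 = 2.5 × 10⁻⁶ M⁻¹ s⁻¹, Ea4 = 101 kJ mol⁻¹)
    target → over-reaction product (k5 = 4.8 × 10⁻⁴ s⁻¹, Ea5 = 103 kJ mol⁻¹)
    starting material + protic impurity → quenched substrate (k6 = 0.11 M⁻¹ s⁻¹, Ea6 = 55.0 kJ mol⁻¹)
    (constants at 100 °C)

Starting material leaves by coupling with the coupling partner into target, by passing on its own into side product A, by pairing into side product B and by quenching with the protic impurity. The homo dimer route makes no difference to Wednesday's target. Divide the coupling rate by the sum of those rates: time drops out, one power of starting material cancels, and what remains is S, a selectivity, the fraction of the starting material leaving at that instant that becomes target.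

At the start of Wednesday's the terms are 0.0753 s⁻¹ for coupling, 0.052 s⁻¹ for side product A, 0.0600 s⁻¹ for pairing, counted twice since each turn takes two, and 0.0495 s⁻¹ for quenching. So S opens at 31.8%. Carry each constant to 70 °C with its activation energy and the same terms become 0.00935 s⁻¹, 0.00270 s⁻¹, 0.00934 s⁻¹ and 0.0105 s⁻¹, so Thursday's opens at 29.3%, and that opening coupling share is the number I carry.

Wednesday's target also decays to over-reaction product. Held for the full 3.0 min, it would keep a factor 0.917, which brings Wednesday's to 29.2%, level with Thursday's. The pairing and quench terms should shrink as their species are used, so I expect S to climb, but by hand I cannot separate these flasks. Monday's is simpler: the opening coupling rate held for 3.0 min gives 0.691%. The same product gives Saturday's 14.0%, but that holds the opening rate fixed, and I expect the rate to fall as starting material and coupling partner are used.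

The forecast reads 0.67%, 10.2%, 36% and 32.4% from Monday's to Wednesday's, with Thursday's highest and “about a third going to target”. The simulation gives 0.671%, 10.3%, 35.8% and 32.5% in that order, so Thursday's comes out highest, 3.3 percentage points ahead of Wednesday's.

In Thursday's at 0.526 min, the protic impurity has a half-life of 0.71 min by its quench, shorter than the 2.5 min of the coupling partner by coupling, and that flask ends with 35.8% of target, above its opening S of 29.3%. A neighbour of Thursday's charged with 0.77 M of protic impurity opens at S = 23.8%, lower than Thursday's, and ends with 30.7% of target.

(The rate constants belong to no real substance; the result is computed.)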